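**Strategy.** The whole plan hangs on taking ring C apart around C4: this ketone carbon is bonded only to C4a of ring A and to C3, so it can be delivered as carbon monoxide between an ortho-iodophenol and a 1-arylvinylboronate carrying ring B. In one palladium-catalysed operation C4a–C4 and C4–C3 are made and the neighbouring phenol oxygen O1 then adds to the vinyl CH2 (future C2), closing the pyranone. The precursors are 2-iodo-5-(triisopropylsilyloxy)phenol and a MOM-protected ring-B vinyl pinacolboronate. C3 is set afterwards by reduction under dynamic kinetic resolution and reoxidation.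

Key step: step 8

Assumption: the target is read as the (3S)-isoflavanone, and 1-(2,3,4-trihydroxyphenyl)ethanone (gallacetophenone) is taken as a commercial starting material.

Design remark: the catechol oxygens are capped before the Claisen step so that the rearrangement frees a single phenol for methylation, and the vinylboronate is made from the methyl ketone through its enol triflate so that boron is fixed at the aryl-bearing carbon by constitution.

**Step 1**
Reactants: 1 4-iodoresorcinol; 2 chlorotriisopropylsilane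
Product: 3 2-iodo-5-(triisopropylsilyloxy)phenol
Conditions: TIPSCl (1.05 equiv), imidazole (2 equiv), CH2Cl2, 0 °C → rt
Reagents that add atoms: chlorotriisopropylsilane, CC(C)[Si](Cl)(C(C)C)C(C)C
Why: Silylation of a phenol with a bulky silyl chloride and imidazole should take place at the unhindered oxygen para to iodine and leave the oxygen flanked by iodine free.

**Step 2**
Reactants: 4 1-(2,3,4-trihydroxyphenyl)ethanone; 5 prenyl bromide
Product: 6 1-[2,3-dihydroxy-4-(3-methylbut-2-enyloxy)phenyl]ethanone
Conditions: prenyl bromide (1.1 equiv), NaHCO3 (1.5 equiv), DMF, 40 °C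
Reagents that add atoms: prenyl bromide, CC(C)=CCBr
Why: Williamson etherification under weak-base control, in which only the 4-OH (para to the acetyl group and not hydrogen-bonded to it) is acidic enough to be ionised by NaHCO3, so alkylation should stop at the 4-O-prenyl ether.

**Step 3**
Reactants: 6 1-[2,3-dihydroxy-4-(3-methylbut-2-enyloxy)phenyl]ethanone; 7 chloromethyl methyl ether
Product: 8 1-[2,3-bis(methoxymethoxy)-4-(3-methylbut-2-enyloxy)phenyl]ethanone
Conditions: MOMCl (4 equiv), iPr2NEt (5 equiv), CH2Cl2, 0 → 40 °C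
Reagents that add atoms: chloromethyl methyl ether, COCCl
Why: Standard MOM ether formation in which excess reagent and warming also cap the hydrogen-bonded 2-OH, while the amine base is too weak to enolise the ketone.

**Step 4**
Reactants: 8 1-[2,3-bis(methoxymethoxy)-4-(3-methylbut-2-enyloxy)phenyl]ethanone
Product: 10 1-[4-hydroxy-2,3-bis(methoxymethoxy)-5-(2-methylbut-3-en-2-yl)phenyl]ethanone, via ortho-dienone 9 (not isolated)
Conditions: PhNEt2, 190 °C, sealed tube, argon
Reagents that add atoms: none
Why: Aromatic Claisen ([3,3]-sigmatropic) rearrangement of the aryl prenyl ether, in which C3 is blocked so the allyl unit is delivered with inversion to C5 and dienone 9 tautomerises to the phenol, the basic solvent holding back acid-promoted cyclisation of the product.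

**Step 5**
Reactants: 10 1-[4-hydroxy-2,3-bis(methoxymethoxy)-5-(2-methylbut-3-en-2-yl)phenyl]ethanone; 11 iodomethane
Product: 12 1-[4-methoxy-2,3-bis(methoxymethoxy)-5-(2-methylbut-3-en-2-yl)phenyl]ethanone
Conditions: MeI (3 equiv), K2CO3 (2 equiv), DMF, rt
Reagents that add atoms: iodomethane, CI
Why: Williamson methylation of the only free phenol, run directly after step 4 so that the ortho-(1,1-dimethylallyl)phenol has no opportunity to cyclise or rearrange.

**Step 6**
Reactants: 12 1-[4-methoxy-2,3-bis(methoxymethoxy)-5-(2-methylbut-3-en-2-yl)phenyl]ethanone; 13 N-phenylbis(trifluoromethanesulfonimide)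
Product: 15 1-[4-methoxy-2,3-bis(methoxymethoxy)-5-(2-methylbut-3-en-2-yl)phenyl]vinyl trifluoromethanesulfonate, via potassium enolate 14 (not isolated)
Conditions: KN(SiMe3)2 (1.1 equiv), THF, −78 °C; then PhNTf2 (1.15 equiv), −78 → 0 °C
Reagents that add atoms: N-phenylbis(trifluoromethanesulfonimide), O=S(=O)(N(c1ccccc1)S(=O)(=O)C(F)(F)F)C(F)(F)F
Why: Kinetic enolisation of the methyl ketone at its only enolisable position followed by O-sulfonylation gives the enol triflate with the leaving group on the aryl-bearing carbon.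

**Step 7**
Reactants: 15 1-[4-methoxy-2,3-bis(methoxymethoxy)-5-(2-methylbut-3-en-2-yl)phenyl]vinyl trifluoromethanesulfonate; 16 bis(pinacolato)diboron
Product: 17 2-{1-[4-methoxy-2,3-bis(methoxymethoxy)-5-(2-methylbut-3-en-2-yl)phenyl]vinyl}-4,4,5,5-tetramethyl-1,3,2-dioxaborolane
Conditions: B2pin2 (1.1 equiv), PdCl2(PPh3)2 (3 mol%), PPh3 (6 mol%), KOPh (1.5 equiv), toluene, 50 °C
Reagents that add atoms: bis(pinacolato)diboron, CC1(C)OB(OC1(C)C)B1OC(C)(C)C(C)(C)O1
Why: Miyaura borylation of an alkenyl triflate, in which the weak base KOPh avoids onward Suzuki coupling and boron replaces the triflate at the same carbon.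

**Step 8**
Reactants: 3 2-iodo-5-(triisopropylsilyloxy)phenol; 17 ring-B 1-arylvinyl pinacolboronate; 18 carbon monoxide
Product: 20 rac-3-[4-methoxy-2,3-bis(methoxymethoxy)-5-(2-methylbut-3-en-2-yl)phenyl]-7-(triisopropylsilyloxy)chroman-4-one, via aryl vinyl ketone 19 (not isolated)
Conditions: 17 (1.3 equiv), Pd(OAc)2 (5 mol%), Xantphos (6 mol%), CO (3 bar), K2CO3 (3 equiv), H2O (5 equiv), anisole, 80 °C
Reagents that add atoms: carbon monoxide, [C-]#[O+]
Why: Zerovalent palladium (from Pd(OAc)2 and Xantphos) inserts into the C–I bond of 3, CO insertion gives an aroyl–palladium species, boronate 17 transmetalates and reductive elimination forms the 2-hydroxyaryl vinyl ketone 19, so C4a–C4 and C4–C3 are made in one catalytic cycle (carbonylative Suzuki–Miyaura coupling of an aryl iodide with an alkenylboron reagent). Under the carbonate base the ortho phenoxide of 19 adds to the terminal vinyl carbon in a 6-endo-trig oxa-Michael reaction (O1–C2), closing ring C as in the classical cyclisation of 2-hydroxyaryl vinyl ketones to chroman-4-ones. The resulting enolate is protonated at C3 without facial bias, so C3 is formed racemic here by design and is set in step 9. The step needs carbonylative over direct coupling, which the CO pressure, the wide-bite-angle diphosphine and the slow transmetalation of the 1,1-disubstituted boronate should secure by giving CO insertion time to occur first. It also needs closure through O1 alone, which is assured because the other ring-A oxygen is silylated and the ring-B oxygens are MOM ethers.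

**Step 9**
Reactants: 20 rac-3-[4-methoxy-2,3-bis(methoxymethoxy)-5-(2-methylbut-3-en-2-yl)phenyl]-7-(triisopropylsilyloxy)chroman-4-one
Product: 21 (3S,4S)-3-[4-methoxy-2,3-bis(methoxymethoxy)-5-(2-methylbut-3-en-2-yl)phenyl]-7-(triisopropylsilyloxy)chroman-4-ol (cis)
Conditions: RuCl[(S,S)-TsDPEN](p-cymene) (3 mol%), HCO2H (5 equiv), Et3N (10 equiv), EtOAc, 40 °C
Reagents that add atoms: none
Why: Noyori asymmetric transfer hydrogenation under dynamic kinetic resolution, in which Et3N epimerises C3 of 20 through the enol faster than reduction and the (S,S)-catalyst delivers hydride to C4 of the (3S)-ketone anti to the aryl group, fixing (4S) and (3S) together as the cis alcohol.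

**Step 10**
Reactants: 21 (3S,4S)-cis-isoflavan-4-ol
Product: 22 (3S)-3-[4-methoxy-2,3-bis(methoxymethoxy)-5-(2-methylbut-3-en-2-yl)phenyl]-7-(triisopropylsilyloxy)chroman-4-one
Conditions: Dess–Martin periodinane (1.3 equiv), CH2Cl2, 0 °C
Reagents that add atoms: none
Why: Dess–Martin oxidation of the benzylic alcohol returns the C4 ketone under base-free conditions, so the now enolisable C3 centre should keep its (S) configuration.

**Step 11**
Reactants: 22 (3S)-7-(triisopropylsilyloxy)-2',3'-bis(methoxymethoxy) isoflavanone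
Product: 23 (3S)-7-hydroxy-3-[4-methoxy-2,3-bis(methoxymethoxy)-5-(2-methylbut-3-en-2-yl)phenyl]chroman-4-one
Conditions: HF·pyridine, pyridine, THF, 0 °C → rt
Reagents that add atoms: none
Why: Fluoride cleavage of the aryl silyl ether, activated by the para carbonyl, proceeds on the acidic side of neutral, which leaves the MOM ethers intact and avoids base-induced enolisation at C3.

**Step 12**
Reactants: 23 (3S)-7-hydroxy-2',3'-bis(methoxymethoxy) isoflavanone
Product: 24 (3S)-3-[2,3-dihydroxy-4-methoxy-5-(2-methylbut-3-en-2-yl)phenyl]-7-hydroxychroman-4-one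
Conditions: 2 M HCl, MeOH/THF, rt
Reagents that add atoms: none
Why: Acid-catalysed acetal exchange removes both MOM ethers as dimethoxymethane, and in dilute acid at room temperature enolisation of C3, cyclodehydration through the 2'-OH and protonation of the monosubstituted alkene should all be slow.

**Compound list**
1 | 4-iodoresorcinol | Oc1ccc(I)c(O)c1 | starting material
2 | chlorotriisopropylsilane | CC(C)[Si](Cl)(C(C)C)C(C)C | starting material
3 | 2-iodo-5-(triisopropylsilyloxy)phenol | CC(C)[Si](Oc1ccc(I)c(O)c1)(C(C)C)C(C)C | intermediate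
4 | 1-(2,3,4-trihydroxyphenyl)ethanone (gallacetophenone) | CC(=O)c1ccc(O)c(O)c1O | starting material
5 | prenyl bromide | CC(C)=CCBr | starting material
6 | 1-[2,3-dihydroxy-4-(3-methylbut-2-enyloxy)phenyl]ethanone | CC(=O)c1ccc(OCC=C(C)C)c(O)c1O | intermediate
7 | chloromethyl methyl ether | COCCl | starting material
8 | 1-[2,3-bis(methoxymethoxy)-4-(3-methylbut-2-enyloxy)phenyl]ethanone | CC(=O)c1ccc(OCC=C(C)C)c(OCOC)c1OCOC | intermediate
9 | 4-acetyl-2,3-bis(methoxymethoxy)-6-(2-methylbut-3-en-2-yl)cyclohexa-2,4-dien-1-one (ortho-dienone, racemic) | CC(=O)C1=CC(C(C)(C)C=C)C(=O)C(OCOC)=C1OCOC | intermediate (not isolated)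
10 | 1-[4-hydroxy-2,3-bis(methoxymethoxy)-5-(2-methylbut-3-en-2-yl)phenyl]ethanone | CC(=O)c1cc(C(C)(C)C=C)c(O)c(OCOC)c1OCOC | intermediate
11 | iodomethane | CI | starting material
12 | 1-[4-methoxy-2,3-bis(methoxymethoxy)-5-(2-methylbut-3-en-2-yl)phenyl]ethanone | CC(=O)c1cc(C(C)(C)C=C)c(OC)c(OCOC)c1OCOC | intermediate
13 | N-phenylbis(trifluoromethanesulfonimide) | O=S(=O)(N(c1ccccc1)S(=O)(=O)C(F)(F)F)C(F)(F)F | starting material
14 | potassium enolate of 12 | [K+].[O-]C(=C)c1cc(C(C)(C)C=C)c(OC)c(OCOC)c1OCOC | intermediate (not isolated)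
15 | 1-[4-methoxy-2,3-bis(methoxymethoxy)-5-(2-methylbut-3-en-2-yl)phenyl]vinyl trifluoromethanesulfonate | C=C(OS(=O)(=O)C(F)(F)F)c1cc(C(C)(C)C=C)c(OC)c(OCOC)c1OCOC | intermediate
16 | bis(pinacolato)diboron | CC1(C)OB(OC1(C)C)B1OC(C)(C)C(C)(C)O1 | starting material
17 | 2-{1-[4-methoxy-2,3-bis(methoxymethoxy)-5-(2-methylbut-3-en-2-yl)phenyl]vinyl}-4,4,5,5-tetramethyl-1,3,2-dioxaborolane | C=C(B1OC(C)(C)C(C)(C)O1)c1cc(C(C)(C)C=C)c(OC)c(OCOC)c1OCOC | intermediate
18 | carbon monoxide | [C-]#[O+] | starting material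
19 | 1-[2-hydroxy-4-(triisopropylsilyloxy)phenyl]-2-[4-methoxy-2,3-bis(methoxymethoxy)-5-(2-methylbut-3-en-2-yl)phenyl]prop-2-en-1-one | C=C(C(=O)c1ccc(O[Si](C(C)C)(C(C)C)C(C)C)cc1O)c1cc(C(C)(C)C=C)c(OC)c(OCOC)c1OCOC | intermediate (not isolated)
20 | rac-3-[4-methoxy-2,3-bis(methoxymethoxy)-5-(2-methylbut-3-en-2-yl)phenyl]-7-(triisopropylsilyloxy)chroman-4-one | C=CC(C)(C)c1cc(C2COc3cc(O[Si](C(C)C)(C(C)C)C(C)C)ccc3C2=O)c(OCOC)c(OCOC)c1OC | intermediate
21 | (3S,4S)-3-[4-methoxy-2,3-bis(methoxymethoxy)-5-(2-methylbut-3-en-2-yl)phenyl]-7-(triisopropylsilyloxy)chroman-4-ol (cis) | C=CC(C)(C)c1cc([C@H]2COc3cc(O[Si](C(C)C)(C(C)C)C(C)C)ccc3[C@H]2O)c(OCOC)c(OCOC)c1OC | intermediate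
22 | (3S)-3-[4-methoxy-2,3-bis(methoxymethoxy)-5-(2-methylbut-3-en-2-yl)phenyl]-7-(triisopropylsilyloxy)chroman-4-one | C=CC(C)(C)c1cc([C@H]2COc3cc(O[Si](C(C)C)(C(C)C)C(C)C)ccc3C2=O)c(OCOC)c(OCOC)c1OC | intermediate
23 | (3S)-7-hydroxy-3-[4-methoxy-2,3-bis(methoxymethoxy)-5-(2-methylbut-3-en-2-yl)phenyl]chroman-4-one | C=CC(C)(C)c1cc([C@H]2COc3cc(O)ccc3C2=O)c(OCOC)c(OCOC)c1OC | intermediate
24 | (3S)-3-[2,3-dihydroxy-4-methoxy-5-(2-methylbut-3-en-2-yl)phenyl]-7-hydroxychroman-4-one | C=CC(C)(C)c1cc([C@H]2COc3cc(O)ccc3C2=O)c(O)c(O)c1OC | target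

**Count.** Total steps: 12. Longest linear sequence: 11 steps (4 → 24 through steps 2–12); the ring-A branch adds step 1.

**Steps most likely to fail**

1. Step 8. The aroyl–palladium intermediate may wait too long for the congested 1,1-disubstituted boronate, so that CO-free coupling, protodeboronation or acylation of a phenoxide oxygen consumes the partners before the ketone forms. Fallback, setting out from 3 and 15 and returning at 20: the roles of the partners are exchanged. Miyaura borylation of 3 (B2pin2, PdCl2(dppf), KOAc, 1,4-dioxane, 80 °C) should give 2-(4,4,5,5-tetramethyl-1,3,2-dioxaborolan-2-yl)-5-(triisopropylsilyloxy)phenol F1. Carbonylative Suzuki–Miyaura coupling of enol triflate 15 with F1 (PdCl2(dppf), K2CO3, KI, CO, anisole, 80 °C) then puts the hindered partner on the electrophile side and lets an unhindered, electron-rich arylboronate transmetalate. The same ketone 19 results and closes to 20 as before.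

2. Step 4. At the temperature the rearrangement needs, the freshly formed ortho-(1,1-dimethylallyl)phenol may lose the allyl unit, rearrange further or cyclise onto the new alkene. Fallback, setting out from 4 and returning at 12: the quaternary benzylic carbon is made by cross-coupling instead of rearrangement. Compound 4 is methylated at the 4-OH (MeI, Li2CO3, DMF) to 1-(2,3-dihydroxy-4-methoxyphenyl)ethanone F2 and protected (MOMCl, iPr2NEt, CH2Cl2) as 1-[4-methoxy-2,3-bis(methoxymethoxy)phenyl]ethanone F3. Bromination at C5, ortho to the methoxy group and meta to the acetyl group (N-bromosuccinimide, MeCN), gives 1-[5-bromo-4-methoxy-2,3-bis(methoxymethoxy)phenyl]ethanone F4. Branched-selective Suzuki–Miyaura allylation of F4 with prenylboronic acid pinacol ester (Pd(OAc)2, bulky biaryl dialkylphosphine, K3PO4, THF/H2O) then delivers 12.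

3. Step 12. While the hindered MOM ethers are being cleaved, acid-promoted enolisation may erode the C3 configuration. Fallback, setting out from 20 and returning at 24: the acid step is moved in front of the stereochemistry-setting step. Racemic 20 is treated with 2 M HCl in MeOH/THF to give rac-3-[2,3-dihydroxy-4-methoxy-5-(2-methylbut-3-en-2-yl)phenyl]-7-(triisopropylsilyloxy)chroman-4-one F5, where C3 is still racemic and only chemoselectivity matters. Silylation (TBSCl, imidazole, DMF) gives the bis(tert-butyldimethylsilyl) ether F6. The conditions of step 9 give the (3S,4S)-cis-isoflavan-4-ol F7 and those of step 10 the (3S)-tris-silyl isoflavanone F8. A single treatment with HF·pyridine in THF then removes all three silyl groups and gives 24 without any acid or base stronger than pyridinium fluoride.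

**Further compounds**
F1 | step 8 | 2-(4,4,5,5-tetramethyl-1,3,2-dioxaborolan-2-yl)-5-(triisopropylsilyloxy)phenol | CC(C)[Si](Oc1ccc(B2OC(C)(C)C(C)(C)O2)c(O)c1)(C(C)C)C(C)C
F2 | step 4 | 1-(2,3-dihydroxy-4-methoxyphenyl)ethanone | CC(=O)c1ccc(OC)c(O)c1O
F3 | step 4 | 1-[4-methoxy-2,3-bis(methoxymethoxy)phenyl]ethanone | CC(=O)c1ccc(OC)c(OCOC)c1OCOC
F4 | step 4 | 1-[5-bromo-4-methoxy-2,3-bis(methoxymethoxy)phenyl]ethanone | CC(=O)c1cc(Br)c(OC)c(OCOC)c1OCOC
F5 | step 12 | rac-3-[2,3-dihydroxy-4-methoxy-5-(2-methylbut-3-en-2-yl)phenyl]-7-(triisopropylsilyloxy)chroman-4-one | C=CC(C)(C)c1cc(C2COc3cc(O[Si](C(C)C)(C(C)C)C(C)C)ccc3C2=O)c(O)c(O)c1OC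
F6 | step 12 | rac-3-[2,3-bis(tert-butyldimethylsilyloxy)-4-methoxy-5-(2-methylbut-3-en-2-yl)phenyl]-7-(triisopropylsilyloxy)chroman-4-one | C=CC(C)(C)c1cc(C2COc3cc(O[Si](C(C)C)(C(C)C)C(C)C)ccc3C2=O)c(O[Si](C)(C)C(C)(C)C)c(O[Si](C)(C)C(C)(C)C)c1OC
F7 | step 12 | (3S,4S)-3-[2,3-bis(tert-butyldimethylsilyloxy)-4-methoxy-5-(2-methylbut-3-en-2-yl)phenyl]-7-(triisopropylsilyloxy)chroman-4-ol (cis) | C=CC(C)(C)c1cc([C@H]2COc3cc(O[Si](C(C)C)(C(C)C)C(C)C)ccc3[C@H]2O)c(O[Si](C)(C)C(C)(C)C)c(O[Si](C)(C)C(C)(C)C)c1OC
F8 | step 12 | (3S)-3-[2,3-bis(tert-butyldimethylsilyloxy)-4-methoxy-5-(2-methylbut-3-en-2-yl)phenyl]-7-(triisopropylsilyloxy)chroman-4-one | C=CC(C)(C)c1cc([C@H]2COc3cc(O[Si](C(C)C)(C(C)C)C(C)C)ccc3C2=O)c(O[Si](C)(C)C(C)(C)C)c(O[Si](C)(C)C(C)(C)C)c1OC
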